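**Retrosynthetic overview**
- The last bonds cut are the four O–CH3 bonds (global demethylation) and the ring B aryl–CH2 bond to the pyranone (Negishi coupling of a ring B bromide with a pyranonylmethylzinc reagent).
- Feature used: the ketone carbon lies between the ring B carbon whose neighbour bears the phenol oxygen and the ring A carbon flanked by C–ethyl and C–OH. Phenol O, C=O, ring A ipso carbon, C–Et and the neighbouring C–OH are O1, C4, C3, C2 and the ester carbon of a 5-bromo-2-ethylchromone-3-carboxylate.
- Key disconnection: the ring A bonds C(Et)–CH and C(OH)–C(CO2Me), made by adding a 1,3-bis(silyloxy)diene to chromone C2, opening the pyranone ring and closing on the 3-ester (Dieckmann). The extra CO2Me is then removed.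
- The chromone comes from 2-bromo-6-fluorobenzoic acid and ethyl 3-oxopentanoate (C-acylation, then fluoride displacement).
- Ring order: ring B (purchased), chromone pyranone ring (step 3), ring A with opening of the chromone ring (step 6), 2-pyranone ring (purchased, attached in step 10).

Key step: step 6

Remark: the target has no stereocentre; tricarbonyl and hydroxypyranone compounds are written as one tautomer, and enol ether geometries that are lost in the following step are left open.

Step 1
Reactants: 1 2-bromo-6-fluorobenzoic acid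
Product: 2 2-bromo-6-fluorobenzoyl chloride
Conditions: (COCl)2, DMF (cat.), CH2Cl2, 0 → 20 °C
Reagents that add atoms: oxalyl chloride, O=C(Cl)C(=O)Cl
Why: DMF-catalysed chlorination through the Vilsmeier-type chloroiminium salt converts the hindered acid into its acid chloride under neutral conditions that leave both aryl halides untouched.

Step 2
Reactants: 2 2-bromo-6-fluorobenzoyl chloride; 3 ethyl 3-oxopentanoate
Product: 4 ethyl 2-(2-bromo-6-fluorobenzoyl)-3-oxopentanoate (racemic, largely enolised)
Conditions: MgCl2, Et3N, MeCN, 0 → 20 °C; 1 M HCl work-up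
Reagents that add atoms: none
Why: MgCl2 and Et3N form the chelated magnesium enolate of the β-ketoester by soft enolisation, and this enolate is acylated on carbon by 2 (Claisen-type C-acylation) because the chelate ties up both oxygens.

Step 3
Reactants: 4 ethyl 2-(2-bromo-6-fluorobenzoyl)-3-oxopentanoate
Product: 5 ethyl 5-bromo-2-ethyl-4-oxo-4H-chromene-3-carboxylate
Conditions: K2CO3, DMF, 70 °C
Reagents that add atoms: none
Why: In an intramolecular nucleophilic aromatic substitution the enolate oxygen of the propionyl ketone displaces the fluoride ortho to the aryl ketone and closes the pyranone ring, fluoride being displaced far faster than bromide in addition–elimination so that bromine stays at C5.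

Step 4
Reactants: 6 methyl acetoacetate
Product: 7 methyl 3-(trimethylsilyloxy)but-2-enoate
Conditions: Me3SiCl, Et3N, hexane, 20 °C
Reagents that add atoms: chlorotrimethylsilane, C[Si](C)(C)Cl
Why: Et3N-mediated O-silylation of the enol form of the β-ketoester (enol silylation) gives the silyl enol ether, whose double-bond geometry is of no consequence for step 5.

Step 5
Reactants: 7 methyl 3-(trimethylsilyloxy)but-2-enoate
Product: 8 1-methoxy-1,3-bis(trimethylsilyloxy)buta-1,3-diene
Conditions: LiN(i-Pr)2, THF, −78 °C; Me3SiCl, −78 → 20 °C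
Reagents that add atoms: chlorotrimethylsilane, C[Si](C)(C)Cl
Why: LiN(i-Pr)2 removes a γ-proton of the vinylogous ester to give the dienolate, which Me3SiCl traps on the ester oxygen (silyl ketene acetal formation) to give the 1,3-bis(silyloxy)diene.

Step 6
Reactants: 5 ethyl 5-bromo-2-ethyl-4-oxo-4H-chromene-3-carboxylate; 8 1-methoxy-1,3-bis(trimethylsilyloxy)buta-1,3-diene
Product: 12 methyl 3-(2-bromo-6-hydroxybenzoyl)-4-ethyl-2,6-dihydroxybenzoate, via silyloxybenzopyrylium triflate 9 (not isolated), via bis-silylated Michael adduct 10 (not isolated), via ring-opened ketodiester phenol 11 (not isolated)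
Conditions: Me3SiOTf (1.2 equiv), CH2Cl2, 20 °C; then 8 (1.5 equiv), 0 → 20 °C; then Et3N, MeOH, 20 °C; then NaOMe, MeOH, 20 → 50 °C; 1 M HCl work-up
Reagents that add atoms: none
Why: Proposed new method: Me3SiOTf silylates the C4 carbonyl of 5 to give benzopyrylium triflate 9, whose C2 is attacked by the CH2 terminus of 8 (Mukaiyama–Michael addition) to give 10, C4 being shielded by its silyloxy group and the peri bromine and no base being present that could take a proton from the 2-ethyl group. Et3N/MeOH then removes the silyl groups and the C3 ester enolate expels the ring B phenoxide by E1cB, so that O1 becomes the ring B hydroxyl and C4 the diaryl ketone of 11; NaOMe finally drives a 6-exo-trig Dieckmann closure of the ketoester carbon onto the former 3-ester, and loss of alkoxide followed by enolisation gives the aromatic ring A of 12. The closest known reaction type is the domino Michael/retro-Michael/aldol sequence of 3-formyl- and 3-acylchromones with 1,3-bis(silyloxy)dienes, which gives 2-hydroxybenzophenones; new here are the alkyl group at C2 (a quaternary centre is formed in the addition) and an ester as the last acceptor, which is why an alkoxide is added for the final stage. No stereocentre has to be controlled, because C2 of 10 is racemic and becomes sp2 on ring opening, and the alkene geometry of 11 equilibrates through its dienolate so that the ester can reach the chain. The step needs closure on the ester and not on the aryl ketone (which would end in a biaryl): the ketone is flanked by the C–Br and C–O carbons of ring B, twisted out of conjugation and deactivated by the ortho phenoxide, whereas the ester is unhindered, and acylation through oxygen (lactone formation) is reversible in NaOMe/MeOH while acylation through carbon ends in an aromatic ring.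

Step 7
Reactants: 12 methyl 3-(2-bromo-6-hydroxybenzoyl)-4-ethyl-2,6-dihydroxybenzoate
Product: 14 (2-bromo-6-hydroxyphenyl)(2-ethyl-4,6-dihydroxyphenyl)methanone, via free 2,6-dihydroxybenzoic acid 13 (not isolated)
Conditions: BBr3 (6 equiv), CH2Cl2, −78 → 20 °C; H2O; then AcOH/H2O, 100 °C
Reagents that add atoms: none
Why: BBr3 converts the phenols into aryloxyboranes that chelate the ester carbonyl so that bromide removes the ester methyl group (boron trihalide dealkylation of a hindered methyl ester) without forming any phenoxide that could attack the C–Br carbon of ring B, and acid 13 then loses CO2 on heating by ipso protonation (protodecarboxylation through its keto tautomer).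

Step 8
Reactants: 14 (2-bromo-6-hydroxyphenyl)(2-ethyl-4,6-dihydroxyphenyl)methanone
Product: 15 (2-bromo-6-methoxyphenyl)(2-ethyl-4,6-dimethoxyphenyl)methanone
Conditions: MeI (excess), K2CO3, DMF, 20 → 40 °C
Reagents that add atoms: iodomethane, CI
Why: Williamson etherification with excess MeI caps all three phenols, including the two hydrogen-bonded to the ketone, at a temperature at which displacement of the ring B bromide by the ring A phenoxide is not expected to compete.

Step 9
Reactants: 16 4-methoxy-6-methyl-2H-pyran-2-one
Product: 17 6-(bromomethyl)-4-methoxy-2H-pyran-2-one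
Conditions: NBS, AIBN (cat.), PhCF3, 85 °C
Reagents that add atoms: N-bromosuccinimide, O=C1CCC(=O)N1Br
Why: Wohl–Ziegler radical bromination takes place at the 6-methyl group because the derived radical is delocalised over the pyranone diene, and radical initiation in a non-polar solvent suppresses ionic bromination at C3.

Step 10
Reactants: 17 6-(bromomethyl)-4-methoxy-2H-pyran-2-one; 15 (2-bromo-6-methoxyphenyl)(2-ethyl-4,6-dimethoxyphenyl)methanone
Product: 19 6-{[2-(2-ethyl-4,6-dimethoxybenzoyl)-3-methoxyphenyl]methyl}-4-methoxy-2H-pyran-2-one, via pyranonylmethylzinc bromide 18 (not isolated)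
Conditions: Zn dust, LiCl, THF, 0 → 20 °C; then 15, Pd(OAc)2 (2 mol %), SPhos (4 mol %), THF, 50 °C
Reagents that add atoms: none
Why: LiCl-assisted insertion of zinc into the activated C–Br bond of 17 gives the benzylic-type zinc reagent 18, which undergoes Negishi coupling with 15 after oxidative addition of zerovalent palladium (from Pd(OAc)2 and SPhos) into the aryl C–Br bond, the hindered ketone, the lactone and the methyl ethers being inert to organozinc.

Step 11
Reactants: 19 6-{[2-(2-ethyl-4,6-dimethoxybenzoyl)-3-methoxyphenyl]methyl}-4-methoxy-2H-pyran-2-one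
Product: 20 6-{[2-(2-ethyl-4,6-dihydroxybenzoyl)-3-hydroxyphenyl]methyl}-4-hydroxy-2H-pyran-2-one
Conditions: BBr3 (10 equiv), CH2Cl2, −78 → 20 °C; ice/H2O
Reagents that add atoms: none
Why: BBr3 cleaves all four O–CH3 bonds by Lewis acid-assisted SN2 demethylation, the two methoxy groups ortho to the ketone through chelation and the para methoxy and pyranone methoxy groups (the latter a vinylogous methyl ester) through oxonium activation, while the aryl–CH2 bond and the lactone are untouched.

**Compound list**
1 | 2-bromo-6-fluorobenzoic acid | O=C(O)c1c(F)cccc1Br | starting material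
2 | 2-bromo-6-fluorobenzoyl chloride | O=C(Cl)c1c(F)cccc1Br | intermediate
3 | ethyl 3-oxopentanoate | CCC(=O)CC(=O)OCC | starting material
4 | ethyl 2-(2-bromo-6-fluorobenzoyl)-3-oxopentanoate (racemic, enolisable) | CCC(=O)C(C(=O)OCC)C(=O)c1c(F)cccc1Br | intermediate
5 | ethyl 5-bromo-2-ethyl-4-oxo-4H-chromene-3-carboxylate | CCOC(=O)c1c(CC)oc2cccc(Br)c2c1=O | intermediate
6 | methyl acetoacetate | COC(=O)CC(C)=O | starting material
7 | methyl 3-(trimethylsilyloxy)but-2-enoate (either geometry) | COC(=O)C=C(C)O[Si](C)(C)C | intermediate
8 | 1-methoxy-1,3-bis(trimethylsilyloxy)buta-1,3-diene | COC(O[Si](C)(C)C)=CC(=C)O[Si](C)(C)C | intermediate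
9 | 5-bromo-3-(ethoxycarbonyl)-2-ethyl-4-(trimethylsilyloxy)chromenylium triflate | CCOC(=O)c1c(CC)[o+]c2cccc(Br)c2c1O[Si](C)(C)C.[O-]S(=O)(=O)C(F)(F)F | intermediate
10 | ethyl 5-bromo-2-ethyl-2-[4-methoxy-4-oxo-2-(trimethylsilyloxy)but-2-en-1-yl]-4-(trimethylsilyloxy)-2H-chromene-3-carboxylate (racemic) | CCOC(=O)C1=C(O[Si](C)(C)C)c2c(Br)cccc2OC1(CC)CC(O[Si](C)(C)C)=CC(=O)OC | intermediate
11 | 1-ethyl 7-methyl (2Z)-2-(2-bromo-6-hydroxybenzoyl)-3-ethyl-5-oxohept-2-enedioate (the cyclising isomer; geometry mobile) | CCOC(=O)/C(=C(/CC)CC(=O)CC(=O)OC)C(=O)c1c(O)cccc1Br | intermediate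
12 | methyl 3-(2-bromo-6-hydroxybenzoyl)-4-ethyl-2,6-dihydroxybenzoate | CCc1cc(O)c(C(=O)OC)c(O)c1C(=O)c1c(O)cccc1Br | intermediate
13 | 3-(2-bromo-6-hydroxybenzoyl)-4-ethyl-2,6-dihydroxybenzoic acid | CCc1cc(O)c(C(=O)O)c(O)c1C(=O)c1c(O)cccc1Br | intermediate
14 | (2-bromo-6-hydroxyphenyl)(2-ethyl-4,6-dihydroxyphenyl)methanone | CCc1cc(O)cc(O)c1C(=O)c1c(O)cccc1Br | intermediate
15 | (2-bromo-6-methoxyphenyl)(2-ethyl-4,6-dimethoxyphenyl)methanone | CCc1cc(OC)cc(OC)c1C(=O)c1c(OC)cccc1Br | intermediate
16 | 4-methoxy-6-methyl-2H-pyran-2-one | COc1cc(C)oc(=O)c1 | starting material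
17 | 6-(bromomethyl)-4-methoxy-2H-pyran-2-one | COc1cc(CBr)oc(=O)c1 | intermediate
18 | bromo[(4-methoxy-2-oxo-2H-pyran-6-yl)methyl]zinc | COc1cc(C[Zn]Br)oc(=O)c1 | intermediate
19 | 6-{[2-(2-ethyl-4,6-dimethoxybenzoyl)-3-methoxyphenyl]methyl}-4-methoxy-2H-pyran-2-one | CCc1cc(OC)cc(OC)c1C(=O)c1c(OC)cccc1Cc1cc(OC)cc(=O)o1 | intermediate
20 | 6-{[2-(2-ethyl-4,6-dihydroxybenzoyl)-3-hydroxyphenyl]methyl}-4-hydroxy-2H-pyran-2-one | CCc1cc(O)cc(O)c1C(=O)c1c(O)cccc1Cc1cc(O)cc(=O)o1 | target

**Step count**
Total steps: 11. Longest linear sequence: 8 steps (1, 2, 3, 6, 7, 8, 10, 11).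

**Steps most likely to fail**

Step 6 (the proposed new method). The benzopyrylium ion may lose a proton from its 2-ethyl group or resist addition at the substituted C2. In the last stage the enolate may acylate through oxygen, or the sequence may stall before the Claisen closure. The fallback uses known chemistry and sets out from acid chloride 2. Friedel–Crafts acylation of purchased 1-ethyl-3,5-dimethoxybenzene (CCc1cc(OC)cc(OC)c1) with 2 (AlCl3, CH2Cl2, 0 °C, short reaction time so that the ortho methoxy group stays intact) should occur at the ring carbon between the ethyl group and a methoxy group, para to the other methoxy group, and give (2-bromo-6-fluorophenyl)(2-ethyl-4,6-dimethoxyphenyl)methanone F1. NaOMe in DMF at 60 °C should then replace the fluoride ortho to the ketone (addition–elimination, fluoride before bromide) and give 15, where the route is rejoined at step 10.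

Step 10. Zinc insertion may be accompanied by Wurtz-type dimerisation of the bromide, the zinc reagent may be protonated, or coupling next to the bulky aroyl group may be slow. The fallback reverses the polarity and sets out from 15. Miyaura borylation (B2pin2, PdCl2(dppf), KOAc, dioxane, 90 °C) should give (2-ethyl-4,6-dimethoxyphenyl)[2-methoxy-6-(4,4,5,5-tetramethyl-1,3,2-dioxaborolan-2-yl)phenyl]methanone F2. Suzuki–Miyaura coupling of F2 with bromide 17 as the sp3 electrophile (Pd(PPh3)4, K3PO4, THF/H2O, 60 °C) should give 19, where the route is rejoined at step 11.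

Step 11. Dealkylation at the pyranone oxygen may remain incomplete, or the liberated polyphenol may degrade during long exposure to BBr3. The fallback replaces Lewis-acid dealkylation by hydrogenolysis and sets out from 14.
- BnBr, K2CO3, DMF should give [2-(benzyloxy)-6-bromophenyl][2,4-bis(benzyloxy)-6-ethylphenyl]methanone F3.
- Purchased 4-hydroxy-6-methyl-2H-pyran-2-one is O-benzylated under Mitsunobu conditions (BnOH, PPh3, diisopropyl azodicarboxylate, THF) to 4-(benzyloxy)-6-methyl-2H-pyran-2-one F4.
- F4 is deprotonated at the 6-methyl group (LiN(SiMe3)2, THF, −78 °C) and transmetalated with ZnCl2 to chloro{[4-(benzyloxy)-2-oxo-2H-pyran-6-yl]methyl}zinc F5.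
- Negishi coupling of F5 with F3 (Pd(OAc)2, SPhos, THF, 50 °C) should give 4-(benzyloxy)-6-{[3-(benzyloxy)-2-[2,4-bis(benzyloxy)-6-ethylbenzoyl]phenyl]methyl}-2H-pyran-2-one F6.
- Hydrogenolysis of F6 (H2, Pd on carbon, EtOAc, 20 °C, stopped after uptake of four equivalents) should remove the four benzyl groups under neutral conditions and give 20.

Further compounds
F1 | step 6 | (2-bromo-6-fluorophenyl)(2-ethyl-4,6-dimethoxyphenyl)methanone | CCc1cc(OC)cc(OC)c1C(=O)c1c(F)cccc1Br
F2 | step 10 | (2-ethyl-4,6-dimethoxyphenyl)[2-methoxy-6-(4,4,5,5-tetramethyl-1,3,2-dioxaborolan-2-yl)phenyl]methanone | CCc1cc(OC)cc(OC)c1C(=O)c1c(OC)cccc1B1OC(C)(C)C(C)(C)O1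
F3 | step 11 | [2-(benzyloxy)-6-bromophenyl][2,4-bis(benzyloxy)-6-ethylphenyl]methanone | CCc1cc(OCc2ccccc2)cc(OCc2ccccc2)c1C(=O)c1c(OCc2ccccc2)cccc1Br
F4 | step 11 | 4-(benzyloxy)-6-methyl-2H-pyran-2-one | Cc1cc(OCc2ccccc2)cc(=O)o1
F5 | step 11 | chloro{[4-(benzyloxy)-2-oxo-2H-pyran-6-yl]methyl}zinc | O=c1cc(OCc2ccccc2)cc(C[Zn]Cl)o1
F6 | step 11 | 4-(benzyloxy)-6-{[3-(benzyloxy)-2-[2,4-bis(benzyloxy)-6-ethylbenzoyl]phenyl]methyl}-2H-pyran-2-one | CCc1cc(OCc2ccccc2)cc(OCc2ccccc2)c1C(=O)c1c(OCc2ccccc2)cccc1Cc1cc(OCc2ccccc2)cc(=O)o1
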